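**Retrosynthetic overview**

1. Target 20 ⇒ Mitsunobu ether bond (ArO–C1) ⇒ triol ketone 18 + umbelliferone 19.
2. 18 ⇒ loss of a traceless CO2H on C5 (photodecarboxylation) ⇒ keto lactone 16 ⇒ C6–C11 bond by a photochemical 6-exo radical conjugate addition (forms the only carbocycle, sets C6) ⇒ alkylidene lactone 15.
3. 15 ⇒ C5=C6 by aldol condensation ⇒ side-chain lactone 12 + keto aldehyde 9.
4. 12 and 9 both ⇒ (R)-lavender lactone 3 ⇒ (R)-linalool 1; 9 arises via butenolide 5, B-alkyl acylation (C9–C10) and ozonolytic excision of two carbons.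
5. Ring order: butyrolactone (step 1, carried as a temporary ring) → cyclohexanone (step 7); the coumarin is bought.

Assumption: C1–C11 are the chain locants of the target (C1 = OCH2, C3 = side-chain carbinol, C6 = ring CH, C7 = ring carbinol, C10 = ring C=O, C11 = CMe2); (R)-(−)-linalool of high ee is taken as the commercial chiral material.

**Route**

Step 1
Reactants: 1 (3R)-3,7-dimethylocta-1,6-dien-3-ol [(R)-(−)-linalool]
Product: 3 (5R)-5-ethenyl-5-methyloxolan-2-one, via lactol 2 (not isolated)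
Conditions: O3 (1.0 equiv, Sudan III end point), CH2Cl2, −78 °C; Me2S; then PhI(OAc)2, TEMPO (cat.), CH2Cl2, rt
Reagents that add atoms: ozone, O=[O+][O-]
Why: Chemoselective ozonolysis of the electron-rich trisubstituted alkene (the vinyl group reacts far more slowly), spontaneous lactol closure and TEMPO/PhI(OAc)2 lactol-to-lactone oxidation; the bought tertiary carbinol centre is untouched and later serves as both C3 and C7.

Step 2
Reactants: 3 (5R)-5-ethenyl-5-methyloxolan-2-one
Product: 5 (5S)-5-ethenyl-5-methylfuran-2(5H)-one, via α-phenylselanyl lactone 4 (not isolated)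
Conditions: LDA, THF, −78 °C; PhSeBr; then H2O2 (30% aq), pyridine, CH2Cl2, 0 °C→rt
Reagents that add atoms: none
Why: Reich–Sharpless α-selenenylation and selenoxide syn-elimination give the endocyclic butenolide; the quaternary centre cannot epimerise (the descriptor changes only through CIP priorities).

Step 3
Reactants: 5 (5S)-5-ethenyl-5-methylfuran-2(5H)-one
Product: 7 (5S)-5-methyl-5-(4-methyl-3-oxopentyl)furan-2(5H)-one, via B-alkyl-9-BBN adduct 6 (not isolated)
Conditions: 9-BBN, THF, 0 °C→rt; then i-PrC(O)SPh, Pd2(dba)3 (cat.), P(2-furyl)3, CuTC, Cs2CO3, THF, 45 °C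
Reagents that add atoms: S-phenyl 2-methylpropanethioate, CC(C)C(=O)Sc1ccccc1
Why: Anti-Markovnikov Brown hydroboration of the only electron-neutral alkene (the conjugated butenolide C=C is inert to 9-BBN), then Liebeskind–Srogl acyl cross-coupling of the B-alkyl-9-BBN with the thioester installs the isopropyl ketone arm (C9–C10); no stereocentre is touched.

Step 4
Reactants: 7 (5S)-5-methyl-5-(4-methyl-3-oxopentyl)furan-2(5H)-one
Product: 9 (2S)-2-hydroxy-2,6-dimethyl-5-oxoheptanal, via glyoxylate ester aldehyde 8 (not isolated)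
Conditions: O3, CH2Cl2, −78 °C; Me2S; then MeOH, NaHCO3 (cat.), rt
Reagents that add atoms: ozone, O=[O+][O-]
Why: Criegee ozonolysis of the butenolide C=C excises two carbons and leaves the tertiary oxygen as a labile glyoxylate ester, which base-catalysed transesterification removes; the non-enolisable α-centre (future C7) is retained.

Step 5
Reactants: 3 (5R)-5-ethenyl-5-methyloxolan-2-one
Product: 12 2-[(2R)-2-methyl-5-oxooxolan-2-yl]ethyl benzoate, via B-alkyl-9-BBN adduct 10 (not isolated), via hydroxyethyl lactone 11 (not isolated)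
Conditions: 9-BBN, THF, 0 °C→rt; H2O2 (30%), aq NaOAc, 0 °C→rt; then BzCl, pyridine, CH2Cl2, 0 °C
Reagents that add atoms: hydrogen peroxide, OO; benzoyl chloride, O=C(Cl)c1ccccc1
Why: Brown hydroboration–oxidation (anti-Markovnikov; buffered peroxide spares the lactone) and benzoylation of the new primary alcohol with a non-enolisable ester; the stereocentre (future C3) is untouched.

Step 6
Reactants: 9 (2S)-2-hydroxy-2,6-dimethyl-5-oxoheptanal; 12 2-[(2R)-2-methyl-5-oxooxolan-2-yl]ethyl benzoate
Product: 15 2-[(2R)-4-[(2S)-2-hydroxy-2,6-dimethyl-5-oxoheptylidene]-2-methyl-5-oxooxolan-2-yl]ethyl benzoate (E/Z mixture), via aldol adduct 13 (not isolated), via mesylate 14 (not isolated)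
Conditions: 12, LDA, THF, −78 °C; add 9 (pre-treated with LiHMDS, −78 °C), −78→−40 °C; AcOH; then MsCl, Et3N, CH2Cl2, 0 °C; DBU, rt
Reagents that add atoms: none
Why: Kinetic lactone-enolate aldol addition to the non-enolisable aldehyde (far more electrophilic than the hindered ketone) followed by mesylation and E1cB elimination (aldol condensation) gives the α-alkylidene lactone (C5=C6); both transient sp3 centres are erased and the alkene geometry is irrelevant.

Step 7
Reactants: 15 2-[(2R)-4-[(2S)-2-hydroxy-2,6-dimethyl-5-oxoheptylidene]-2-methyl-5-oxooxolan-2-yl]ethyl benzoate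
Product: 16 2-[(2R)-4-[(1R,2S)-2-hydroxy-2,6,6-trimethyl-5-oxocyclohexyl]-2-methyl-5-oxooxolan-2-yl]ethyl benzoate (both epimers at oxolane C4)
Conditions: Mes-Acr-Me+ BF4− (5 mol %), n-Bu4NBr (20 mol %), 2,4,6-collidinium triflate (20 mol %), 1,2-dichloroethane, 450 nm LEDs, rt, Ar
Reagents that add atoms: none
Why: Proposed new method: an acridinium/bromide co-catalysed, redox-neutral photochemical cycloisomerisation in which photo-oxidised bromide gives Br•, which abstracts the weak tertiary α-keto C–H (about 88 kcal/mol against 87.5 for H–Br); the tertiary α-keto radical then closes 6-exo onto the alkylidene-lactone β-carbon (C6) through a chair transition state with the C7 methyl equatorial and the C7 hydroxyl axial (avoiding the syn-axial clash with a C11 methyl), and the α-lactone radical takes H from HBr (chain) or is reduced by the acridine radical and protonated, which sets C6 (R) cis to the C7–OH, the isomer that is also thermodynamically preferred; the closest known chemistry is bromine-radical HAT in photoredox C(sp3)–H functionalisation combined with intramolecular Giese-type radical conjugate addition (polarity-mismatched here, offset by intramolecularity).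

Step 8
Reactants: 16 2-[(2R)-4-[(1R,2S)-2-hydroxy-2,6,6-trimethyl-5-oxocyclohexyl]-2-methyl-5-oxooxolan-2-yl]ethyl benzoate
Product: 18 (3R,4S)-3-[(3R)-3,5-dihydroxy-3-methylpentyl]-4-hydroxy-2,2,4-trimethylcyclohexan-1-one, via lithium carboxylate 17 (not isolated)
Conditions: LiOH, THF/H2O, rt; then Mes-Acr-Ph+ BF4− (5 mol %), (PhS)2 (10 mol %), CF3CH2OH, 450 nm LEDs, rt; aq NH4Cl
Reagents that add atoms: none
Why: Saponification of lactone and benzoate, then acridinium/disulfide photoredox hydrodecarboxylation (carboxylate SET oxidation, CO2 loss, thiol HAT) removes the activating carboxyl; the carbon that loses CO2 becomes the C5 methylene, so its configuration is irrelevant and C3, C6 and C7 are untouched.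

Step 9
Reactants: 18 (3R,4S)-3-[(3R)-3,5-dihydroxy-3-methylpentyl]-4-hydroxy-2,2,4-trimethylcyclohexan-1-one; 19 7-hydroxy-2H-chromen-2-one (umbelliferone)
Product: 20 7-{[(3R)-3-hydroxy-5-[(1R,2S)-2-hydroxy-2,6,6-trimethyl-5-oxocyclohexyl]-3-methylpentyl]oxy}-2H-chromen-2-one
Conditions: PPh3, DIAD, THF, 0 °C→rt
Reagents that add atoms: none
Why: Mitsunobu etherification of the only primary alcohol with the acidic phenol (pKa about 7.8); the two tertiary alcohols and the ketone are inert and no stereocentre is involved.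

**Compound list**

1 | (3R)-3,7-dimethylocta-1,6-dien-3-ol, (R)-(−)-linalool | C=C[C@](C)(O)CCC=C(C)C | starting material
2 | (5R)-5-ethenyl-5-methyloxolan-2-ol (lactol, anomers) | C=C[C@]1(C)OC(O)CC1 | intermediate
3 | (5R)-5-ethenyl-5-methyloxolan-2-one | C=C[C@]1(C)OC(=O)CC1 | intermediate
4 | (5R)-5-ethenyl-5-methyl-3-(phenylselanyl)oxolan-2-one (C3 epimers) | C=C[C@]1(C)OC(=O)C([Se]c2ccccc2)C1 | intermediate
5 | (5S)-5-ethenyl-5-methylfuran-2(5H)-one | C=C[C@]1(C)OC(=O)C=C1 | intermediate
6 | 9-{2-[(2S)-2-methyl-5-oxo-2,5-dihydrofuran-2-yl]ethyl}-9-borabicyclo[3.3.1]nonane | B1(CC[C@]2(C)OC(=O)C=C2)C2CCCC1CCC2 | intermediate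
7 | (5S)-5-methyl-5-(4-methyl-3-oxopentyl)furan-2(5H)-one | CC(C)C(=O)CC[C@]1(C)OC(=O)C=C1 | intermediate
8 | (2S)-2,6-dimethyl-1,5-dioxoheptan-2-yl oxoacetate | CC(C)C(=O)CC[C@](C)(OC(=O)C=O)C=O | intermediate
9 | (2S)-2-hydroxy-2,6-dimethyl-5-oxoheptanal | CC(C)C(=O)CC[C@](C)(O)C=O | intermediate
10 | 9-{2-[(2S)-2-methyl-5-oxooxolan-2-yl]ethyl}-9-borabicyclo[3.3.1]nonane | B1(CC[C@]2(C)OC(=O)CC2)C2CCCC1CCC2 | intermediate
11 | (5R)-5-(2-hydroxyethyl)-5-methyloxolan-2-one | OCC[C@]1(C)OC(=O)CC1 | intermediate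
12 | 2-[(2R)-2-methyl-5-oxooxolan-2-yl]ethyl benzoate | O=C(OCC[C@]1(C)OC(=O)CC1)c1ccccc1 | intermediate
13 | 2-[(2R)-4-[(2S)-1,2-dihydroxy-2,6-dimethyl-5-oxoheptyl]-2-methyl-5-oxooxolan-2-yl]ethyl benzoate (diastereomers) | CC(C)C(=O)CC[C@](C)(O)C(O)C1C[C@](C)(CCOC(=O)c2ccccc2)OC1=O | intermediate
14 | 2-[(2R)-4-[(2S)-2-hydroxy-1-(methanesulfonyloxy)-2,6-dimethyl-5-oxoheptyl]-2-methyl-5-oxooxolan-2-yl]ethyl benzoate (diastereomers) | CC(C)C(=O)CC[C@](C)(O)C(OS(C)(=O)=O)C1C[C@](C)(CCOC(=O)c2ccccc2)OC1=O | intermediate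
15 | 2-[(2R)-4-[(2S)-2-hydroxy-2,6-dimethyl-5-oxoheptylidene]-2-methyl-5-oxooxolan-2-yl]ethyl benzoate (E/Z) | CC(C)C(=O)CC[C@](C)(O)C=C1C[C@](C)(CCOC(=O)c2ccccc2)OC1=O | intermediate
16 | 2-[(2R)-4-[(1R,2S)-2-hydroxy-2,6,6-trimethyl-5-oxocyclohexyl]-2-methyl-5-oxooxolan-2-yl]ethyl benzoate (oxolane C4 epimers) | CC1(C)C(=O)CC[C@](C)(O)[C@@H]1C1C[C@](C)(CCOC(=O)c2ccccc2)OC1=O | intermediate
17 | lithium (4R)-4,6-dihydroxy-2-[(1R,2S)-2-hydroxy-2,6,6-trimethyl-5-oxocyclohexyl]-4-methylhexanoate (C2 epimers) | CC1(C)C(=O)CC[C@](C)(O)[C@@H]1C(C[C@@](C)(O)CCO)C(=O)[O-].[Li+] | intermediate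
18 | (3R,4S)-3-[(3R)-3,5-dihydroxy-3-methylpentyl]-4-hydroxy-2,2,4-trimethylcyclohexan-1-one | CC1(C)C(=O)CC[C@](C)(O)[C@@H]1CC[C@@](C)(O)CCO | intermediate
19 | 7-hydroxy-2H-chromen-2-one (umbelliferone) | O=c1ccc2ccc(O)cc2o1 | starting material
20 | 7-{[(3R)-3-hydroxy-5-[(1R,2S)-2-hydroxy-2,6,6-trimethyl-5-oxocyclohexyl]-3-methylpentyl]oxy}-2H-chromen-2-one | CC1(C)C(=O)CC[C@](C)(O)[C@@H]1CC[C@@](C)(O)CCOc1ccc2ccc(=O)oc2c1 | target

**Step count and risks**

Total step count: 9. Longest linear sequence: 8 steps (1 → 3 → 5 → 7 → 9 → 15 → 16 → 18 → 20).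

The three steps most likely to fail:

Step 7, the proposed new photochemical ring closure, is the most uncertain. Br• may prefer the allylic C4–H of the alkylidene lactone, and the α-keto radical adds to an electron-poor alkene against polarity, so conversion and the kinetic C6 ratio are untested. The fallback sets out from 15 and comes back to the route at 16. It is the classical base-mediated intramolecular Michael addition (KOt-Bu 0.2 equiv, t-BuOH/THF, 0 °C→rt), a polar enolate closure under thermodynamic control. Retro-Michael/Michael equilibration through the acidic C5–H funnels the material to the same cis isomer, estimated at about 2 kcal/mol more stable because the trans isomer needs a syn-axial Me/Me pair. No further compound arises (F0).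

Step 6 may suffer from the hindered, α-oxido aldehyde (slow addition, α-ketol rearrangement of 9, or incomplete elimination). The fallback sets out from 12 and comes back at 15. Lactone 12 is phosphonylated (LDA 2.2 equiv, ClP(O)(OEt)2, THF, −78 °C→rt; enol phosphate then 1,3-phosphorus shift) to diethyl [(5S)-5-[2-(benzoyloxy)ethyl]-5-methyl-2-oxooxolan-3-yl]phosphonate F1. Horner–Wadsworth–Emmons olefination of F1 with 9 (LiCl, DBU, MeCN) then gives 15 directly.

Step 3 may fail at the acyl cross-coupling of the hindered B-alkyl-9-BBN in the presence of the butenolide. The fallback sets out from 5 and comes back at 7. Hydroboration–oxidation (9-BBN; H2O2, aq NaOAc) gives (5S)-5-(2-hydroxyethyl)-5-methylfuran-2(5H)-one F2. Appel iodination (I2, PPh3, imidazole) gives (5S)-5-(2-iodoethyl)-5-methylfuran-2(5H)-one F3. Zinc insertion (Zn dust, LiCl, THF) gives iodo{2-[(2S)-2-methyl-5-oxo-2,5-dihydrofuran-2-yl]ethyl}zinc F4, and Fukuyama coupling with S-ethyl 2-methylpropanethioate (PdCl2(PPh3)2, toluene, rt) delivers 7.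

Further compounds
F0 | step 7 | none | none
F1 | step 6 | diethyl [(5S)-5-[2-(benzoyloxy)ethyl]-5-methyl-2-oxooxolan-3-yl]phosphonate (C3 epimers) | CCOP(=O)(OCC)C1C[C@](C)(CCOC(=O)c2ccccc2)OC1=O
F2 | step 3 | (5S)-5-(2-hydroxyethyl)-5-methylfuran-2(5H)-one | OCC[C@]1(C)OC(=O)C=C1
F3 | step 3 | (5S)-5-(2-iodoethyl)-5-methylfuran-2(5H)-one | ICC[C@]1(C)OC(=O)C=C1
F4 | step 3 | iodo{2-[(2S)-2-methyl-5-oxo-2,5-dihydrofuran-2-yl]ethyl}zinc | I[Zn]CC[C@]1(C)OC(=O)C=C1
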